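## Structural features

The target is an all-epicatechin B-type procyanidin tetramer: four flavan-3-ol units, each a phloroglucinol-type ring A fused to a dihydropyran ring with a catechol ring B at C2. The units are joined by three doubly benzylic C–C bonds, C4(unit 1)–C6(unit 2), C4(unit 2)–C8(unit 3) and C4(unit 3)–C6(unit 4). It has eleven stereocentres: C2 and C3 in every unit (2R,3R as in (−)-epicatechin, aryl and hydroxyl cis) and C4 in units 1 to 3, each C2–C3–C4 triad being 2,3-cis and 3,4-trans (4β). Sixteen phenolic and four secondary hydroxyls make the free compound sensitive to air and base. The interflavan bonds ionise under acid, and C2 epimerises under base once the ring B phenols are free. The C4 stereocentres are not the real difficulty, because a C4 cation is captured anti to the C3 oxygen. The real difficulty is regiochemistry: two of the three links go to C6, whereas C8 is the innately more nucleophilic carbon of ring A. Unit 4 is special: its C4 is a methylene, and its ring A is attached through C6, the carbon para to O1 and flanked by the oxygenated carbons C5 and C7. Before the pyran ring exists, that ring is therefore a locally symmetric 4-hydroxy-2,6-dialkoxyphenyl group whose two positions ortho to the phenol are equivalent. The key step exploits this: the pyran ring O1–C2–C3–C4–C4a–C8a of unit 4 is the formal [4+2] adduct of the o-quinone methide C4=C4a–C8a=O1 and a cis C2=C3 alkene, with silicon at C3 standing in for the hydroxyl.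

## Logic of the disconnections

**28 ⇒ 27.** Nineteen benzyl C–O bonds and two aryl C–Br bonds are cut last. The free oligomer tolerates neither acid, base nor oxidants, so every earlier operation is done on a lipophilic, chromatographable series. The forward step must cleave all of them in one hydrogenolysis without acid damage from the hydrogen bromide that is released.

**27 ⇒ 25.** The C3–O bond of unit 4 is exchanged for a C3–Si bond. An oxygen on the alkene would reverse the polarity of the cycloaddition, whereas silicon keeps the required regiochemistry and is later replaced by hydroxyl with retention. The forward oxidation must not trigger β-elimination of the ring oxygen O1.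

**25 ⇒ 16 + 22.** The bonds O1–C2 and C3–C4 of unit 4 are cut. This removes one ring, two bonds and two stereocentres and splits the molecule into a trimer-sized partner and a small alkene. The forward step must bond the methylene carbon to the silicon-bearing carbon, add suprafacially (cis), and choose one face.

**22 ⇒ 21 ⇒ 18 + 19 ⇒ 17.** The Z double bond comes from an alkyne by syn addition of hydrogen, the C(sp)–Si bond from an acetylide and a chlorosilane, and the alkyne carbon from an aldehyde. The demand is isomeric purity of the Z-alkene, because any E-isomer would give the 2,3-trans series.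

**16 ⇒ 15 ⇒ 14.** The bond between ring A of unit 4 and its future C4 carbon is cut. In 14 the two positions ortho to the phenolic oxygen are equivalent, so ortho-formylation can give only one constitution. The demand is mono-formylation and a mild reduction.

**14 ⇒ 8 + 12 (through 13), then 12 ⇒ 10 ⇒ 9.** The C4(unit 3)–C6(unit 4) bond is cut. A C4 cation is reliably formed from a 4-alkoxy group and captured anti to the C3 oxygen. Tin marks the one carbon of the arene that lies between the two benzyloxy groups, so only the C6 connectivity can arise. The forward step needs ipso attack to be faster than loss of tin, at a temperature at which the existing interflavan bonds do not ionise. The tin is placed by directed lithiation between the two benzyloxy groups.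

**8 ⇒ 7 + 4.** The C4(unit 2)–C8(unit 3) bond is cut. The leaving groups are orthogonal: sulfur on 7 is activated by a thiophile, while the 4-alkoxy group of 4 must stay untouched so that it can serve in the next coupling. Attack at C8 is the innate preference of 4.

**7 ⇒ 5 + 6.** The C4(unit 1)–C6(unit 2) bond is cut. Bromine at C8 of 6 leaves C6 as the only free ring A position. Bromine at C8 of 5 stops the electrophile from condensing with itself through its own C8. The hard Lewis acid must ionise the C–O bond of 5 and leave the C–S bond of 6.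

**6 ⇒ 5 ⇒ 4 ⇒ 3 ⇒ 1.** The C4–S, C8–Br, C4–O and O–benzyl bonds are cut. All three upper units come from one chiral-pool monomer, so their C2 and C3 stereocentres are bought, not made.

## Other disconnections considered

**Alternative 1:** The cut is through the three C4–C4a bonds of units 1, 2 and 3. In the forward direction acid ionises three benzylic carbinol centres of an open-chain precursor, and each cation is taken up by the ortho carbon of the aryl ether of its own unit, which closes three pyran rings and gives A1.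
- In its favour: the 4→6 or 4→8 connectivity is fixed beforehand by which aryl carbon carries each carbinol, so no intermolecular Friedel–Crafts regiochemistry and no bromine caps on units 1 and 2 are needed. On this structural point it is better than the chosen plan.
- Also in its favour: the ring closure is a known type of Friedel–Crafts cyclisation, which is better precedented than the silyl-alkene cycloaddition, and three rings form in one operation.
- Against it: three C4 stereocentres are set at once by 1,2-induction only, and the required 3,4-trans product places the large aryl group pseudo-axial in each forming ring. The chosen plan sets these centres one at a time by capture of a ring-bound cation anti to the C3 oxygen.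
- Against it: the three cations can be captured by the wrong ring, and the benzylic C2–O ethers of the open-chain stage can ionise under the same acid.
- Step economy is worse: units 1 to 3 must be built from achiral pieces with asymmetric steps, whereas the chosen plan buys them.

**Alternative 2:** The cut is through C3–C4 and the O1–C2 lactol bond of one unit. In the forward direction an o-quinone methide formed from a ring A benzhydrol takes up the enamine of a protected glycolaldehyde (secondary-amine catalysis) at C4, and the phenol closes onto the aldehyde to give lactol A2. A2 carries a flavan with a C4 methylene and a C8 bromine, so this flavan can only be the terminal unit 4 and the lactol ring is read as unit 3.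
- In its favour: C3 and C4 are set under catalyst control on a quinone methide whose terminus is prochiral. On absolute stereocontrol and on precedent it is better than the chosen key step.
- Against it: ring B is still missing. It has to be added to C2 through an oxocarbenium ion, where attack anti to the C3 benzyloxy group would give the 2,3-trans series, not the 2,3-cis series needed here.
- Against it: the syn or anti outcome of the conjugate addition must also match 3,4-trans.
- In the chosen plan these three centres of unit 3 come from the chiral pool, and only unit 4 is built. Step economy is therefore worse for alternative 2, and the two are equal in the need for a bromine cap.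

**Alternative 3:** The cut is the C4–C4a bond of unit 4. In the forward direction Sc(OTf)3 opens the terminal epoxide of an O1-linked 1-aryl-2,3-epoxypropyl ether, and the ortho carbon of the symmetric ring A attacks the CH2 terminus to give A3.
- In its favour: C2 and C3 come from an enantiopure epoxy alcohol, so absolute configuration and the cis relation are fixed by a reagent before the ring closes. This is better than the substrate control of the chosen plan.
- In its favour: the ring closure is a known reaction type, and from the common phenol 14 it needs two steps to A3 against four in the chosen plan (formylation, reduction, cycloaddition, oxidation). It is better on precedent and on step economy.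
- Against it: the ether must be made by substitution with inversion at a secondary benzylic carbon that bears an electron-rich aryl group, where ionisation erodes configuration.
- Against it: the Lewis acid acts on a trimer whose interflavan bonds and benzylic C2–O bond can ionise, and attack at C3 to give a dihydrobenzofuran competes with the wanted closure.
- The chosen plan forms O1–C2 and C3–C4 together without any Lewis acid on the trimer. Both plans use the same ring A symmetry and end with the same hydrogenolysis.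

Key step: step 15

**Remarks on the chemistry**

- Naming. "Bn5-EC" is a 3,5,7,3',4'-penta-O-benzyl-(2R,3R)-epicatechin unit (2-aryl and 3-benzyloxy both α). "BrBn5-EC" is the same unit with bromine at C8. "4β" means on the face opposite to the 3-benzyloxy group; "3α" means cis to the 2-aryl group.
- Assumption. 3,5-Bis(benzyloxy)phenol (9) is taken as a purchasable compound.
- Spectator groups. Bromine caps at C8 of units 1 and 2 are carried from step 5 to step 17 and fall in the last step. Apart from these two atoms, 16 is the trimer saligenin and 25 the C3-silylated tetramer that the key step calls for.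
- Check of the key-step structures. The structures of 16, 22 and 25 were re-derived from the target (hydroxymethyl ortho to the free phenol and next to a benzyloxy-bearing carbon, flavanyl group para to the phenol, Z-alkene, silicon cis to the C2 aryl group). No correction to them is needed.
- Changes to the design of the key-step partners.
  1. The quinone methide is released from 16 in the flask through a benzylic carbonate next to a magnesium phenoxide, not by heating or by acid. A β-silyl benzylic ether such as 25 and the interflavan bonds are both acid-labile, and stereospecific transfer of the Z geometry needs a concerted, low-temperature addition.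
  2. The aryl nucleophile 12 gets its tin by directed lithiation of a symmetric arene, so the site of attack is fixed without a separate halogenation route.
  3. Both faces of the quinone methide stay open to the alkene. This is not solved by design; it is handled by separating diastereomers.

## Steps

**Step 1**
Reactants: 1 (−)-epicatechin
Product: 3 3,5,7,3',4'-penta-O-benzylepicatechin (Bn5-EC), via 5,7,3',4'-tetra-O-benzylepicatechin 2 (not isolated)
Conditions: BnBr, K2CO3, DMF, 0 °C → rt; then NaH, BnBr, 0 °C → rt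
Reagents that add atoms: benzyl bromide, BrCc1ccccc1
Why: Williamson etherification; carbonate alkylates the four phenols first, which removes the free phenols that make C2 base-labile, and NaH then alkylates the secondary alkoxide; C2 and C3 are not touched.

**Step 2**
Reactants: 3 Bn5-EC
Product: 4 4β-(2-ethoxyethoxy)-Bn5-EC
Conditions: DDQ, 2-ethoxyethanol, CH2Cl2, rt
Reagents that add atoms: 2-ethoxyethanol, CCOCCO
Why: Benzylic hydride abstraction by DDQ gives the C4 cation stabilised by the ring A oxygens; the alcohol adds anti to the 3-benzyloxy group, so the (temporary) C4 centre should be 4β.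

**Step 3**
Reactants: 4 4β-(2-ethoxyethoxy)-Bn5-EC
Product: 5 4β-(2-ethoxyethoxy)-BrBn5-EC (bromine at C8)
Conditions: NBS, CH2Cl2, −78 → 0 °C, dark
Reagents that add atoms: N-bromosuccinimide, O=C1CCC(=O)N1Br
Why: Electrophilic aromatic bromination goes to C8, the more nucleophilic and less flanked of the two free ring A carbons; one equivalent at low temperature should avoid dibromination.

**Step 4**
Reactants: 5 4β-(2-ethoxyethoxy)-BrBn5-EC
Product: 6 4β-[(2,6-dimethylphenyl)sulfanyl]-BrBn5-EC
Conditions: 2,6-Me2C6H3SH (3 equiv), BF3·OEt2 (0.5 equiv), CH2Cl2, −78 → −40 °C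
Reagents that add atoms: 2,6-dimethylbenzenethiol, Cc1cccc(C)c1S
Why: SN1 exchange through the C4 cation; the soft thiol captures it anti to the 3-benzyloxy group (4β), and the C–S bond formed no longer responds to the hard Lewis acid.

**Step 5**
Reactants: 5 4β-(2-ethoxyethoxy)-BrBn5-EC; 6 4β-[(2,6-dimethylphenyl)sulfanyl]-BrBn5-EC
Product: 7 BrBn5-EC-(4β→6)-[4β-(2,6-dimethylphenylsulfanyl)-BrBn5-EC]
Conditions: BF3·OEt2 (0.5 equiv), CH2Cl2, −78 → −30 °C; 6 in 2.5-fold excess, 5 added slowly
Reagents that add atoms: none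
Why: Friedel–Crafts alkylation with orthogonal leaving groups: BF3 ionises only the C4–O bond of 5, and the cation is captured at C6 of 6, its only free ring A carbon because C8 is capped by bromine; attack anti to the 3-benzyloxy group sets C4 of unit 1 as 4β.

**Step 6**
Reactants: 7 dimer sulfide; 4 4β-(2-ethoxyethoxy)-Bn5-EC
Product: 8 BrBn5-EC-(4β→6)-BrBn5-EC-(4β→8)-[4β-(2-ethoxyethoxy)-Bn5-EC]
Conditions: I2, Ag2O, 4 Å MS, CH2Cl2, −78 → −20 °C; 4 in 3-fold excess
Reagents that add atoms: none
Why: Thiophilic activation ionises the C4–S bond of unit 2 and leaves the 2-ethoxyethoxy group of 4 alone; the cation is captured at C8 of 4 (innate preference over C6) anti to the 3-benzyloxy group, which sets C4 of unit 2 as 4β; Ag2O takes up the acid, so the interflavan bond already present is not exposed to it.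

**Step 7**
Reactants: 9 3,5-bis(benzyloxy)phenol
Product: 10 [3,5-bis(benzyloxy)phenoxy]triisopropylsilane
Conditions: TIPSCl, imidazole, DMF, rt
Reagents that add atoms: chlorotriisopropylsilane, CC(C)[Si](Cl)(C(C)C)C(C)C
Why: Silylation of the phenol; the bulky silyl ether is a poor director and shields both neighbouring ring carbons in the next step.

**Step 8**
Reactants: 10 [3,5-bis(benzyloxy)phenoxy]triisopropylsilane
Product: 12 [2,6-bis(benzyloxy)-4-(triisopropylsilyloxy)phenyl]trimethylstannane, via aryllithium 11 (not isolated)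
Conditions: n-BuLi, THF, 0 °C; then Me3SnCl, −78 °C → rt
Reagents that add atoms: chlorotrimethylstannane, C[Sn](C)(C)Cl
Why: Directed ortho-lithiation takes the ring hydrogen between the two benzyloxy groups (two coordinating oxygens, most acidic site), and stannylation fixes that carbon as the later point of attachment; the symmetric product is easily told from any isomer.

**Step 9**
Reactants: 8 trimer 4-(2-ethoxyethyl) ether; 12 arylstannane
Product: 14 BrBn5-EC-(4β→6)-BrBn5-EC-(4β→8)-Bn5-EC bearing 4β-[2,6-bis(benzyloxy)-4-hydroxyphenyl] on unit 3, via trimer aryl silyl ether 13 (not isolated)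
Conditions: TMSOTf (1.2 equiv), CH2Cl2, −78 → −40 °C, 12 (2.5 equiv); Et3N; then TBAF, THF, 0 °C
Reagents that add atoms: none
Why: Ionisation of the 4-alkoxy group gives the C4 cation of unit 3, which attacks the tin-bearing carbon (ipso-destannylating Friedel–Crafts alkylation, no proton released) anti to the 3-benzyloxy group, setting C4 of unit 3 as 4β; because tin sits para to the silyloxy group, only the C6 connectivity of unit 4 can arise; fluoride then removes the aryl silyl ether and precipitates the tin.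

**Step 10**
Reactants: 14 trimer phenol
Product: 15 trimer bearing 4β-[2,6-bis(benzyloxy)-3-formyl-4-hydroxyphenyl] on unit 3
Conditions: MgCl2, Et3N, (CH2O)n, THF, reflux
Reagents that add atoms: paraformaldehyde (as formaldehyde), C=O
Why: Magnesium-phenoxide-directed ortho-formylation; the two positions ortho to the phenol are equivalent by the local symmetry of the ring, so one constitution results, and the non-phenolic rings of units 1 to 3 do not react.

**Step 11**
Reactants: 15 trimer salicylaldehyde
Product: 16 trimer bearing 4β-[2,6-bis(benzyloxy)-4-hydroxy-3-(hydroxymethyl)phenyl] on unit 3 (saligenin)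
Conditions: NaBH4, THF/MeOH, 0 °C; buffered work-up (pH 7)
Reagents that add atoms: none
Why: Hydride reduction of the aldehyde; the electron-rich saligenin is kept away from acid and used soon after isolation.

**Step 12**
Reactants: 17 3,4-bis(benzyloxy)benzaldehyde
Product: 18 1,2-bis(benzyloxy)-4-ethynylbenzene
Conditions: dimethyl (1-diazo-2-oxopropyl)phosphonate, K2CO3, MeOH, rt
Reagents that add atoms: dimethyl (1-diazo-2-oxopropyl)phosphonate, CC(=O)C(=[N+]=[N-])P(=O)(OC)OC
Why: Seyferth–Gilbert homologation in the Ohira–Bestmann variant; a non-enolisable electron-rich aryl aldehyde is an ideal substrate.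

**Step 13**
Reactants: 18 1,2-bis(benzyloxy)-4-ethynylbenzene; 19 benzylchlorodimethylsilane
Product: 21 benzyl{[3,4-bis(benzyloxy)phenyl]ethynyl}dimethylsilane, via lithium acetylide 20 (not isolated)
Conditions: n-BuLi, THF, −78 °C; then 19, −78 °C → rt
Reagents that add atoms: none
Why: Deprotonation of the terminal alkyne and C-silylation of the acetylide at silicon.

**Step 14**
Reactants: 21 alkynylsilane
Product: 22 (Z)-benzyl{2-[3,4-bis(benzyloxy)phenyl]ethenyl}dimethylsilane
Conditions: H2 (1 atm), Pd/CaCO3 poisoned with Pb(OAc)2, quinoline, EtOAc, rt; stopped at one equivalent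
Reagents that add atoms: none
Why: Syn delivery of hydrogen on the poisoned palladium surface gives the Z-alkene; aryl benzyl ethers and the benzyl–silicon bond are not cleaved under these conditions.

**Step 15**
Reactants: 16 trimer saligenin; 22 Z-vinylsilane
Product: 25 BrBn5-EC-(4β→6)-BrBn5-EC-(4β→8)-Bn5-EC-(4β→6)-[5,7,3',4'-tetra-O-benzyl-3-deoxy-3α-(benzyldimethylsilyl)epicatechin], via benzylic carbonate 23 (not isolated), via quinone methide 24 (not isolated)
Conditions: t-BuMgCl (2.1 equiv), PhMe/Et2O, −78 °C; Boc2O (1.05 equiv); 22 (5 equiv); −78 → 20 °C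
Reagents that add atoms: none
Why: Proposed new method: O-acylation of the benzylic magnesium alkoxide gives carbonate 23, whose phenoxide expels tert-butyl carbonate on warming and releases the magnesium-bound o-quinone methide 24 (C4 methylene, C8a carbonyl) without acid, and 24 then reacts as an electron-poor heterodiene with the electron-rich Z-alkene 22 in an inverse-demand [4+2] cycloaddition; the closest known reaction type is the hetero-Diels–Alder reaction of o-quinone methides, released in the same way from O-acylated salicyl alcohols, with enol ethers and electron-rich styrenes to give 2-substituted chromans, whereas a β-silylstyrene has not been used as the two-carbon partner. The pyran ring of unit 4 is closed by this single intermolecular cycloaddition, which forms C3–C4 and O1–C2 together. Regiochemistry follows charge stabilisation: the methylene carbon bonds to the silicon-bearing carbon because the positive charge that builds up on the other alkene carbon is benzylic to the 3,4-bis(benzyloxy)phenyl ring and β to silicon, and the phenoxide oxygen closes onto that carbon. The cis relation of the C2 aryl group and the C3 silyl group is controlled by the Z geometry of 22, which is carried over by suprafacial addition as long as bond formation stays concerted; acid-free release of 24 at low temperature is chosen for this reason, because a long-lived β-silyl benzylic cation could rotate or lose silicon. The absolute configuration at C2 and C3 is controlled only by the stereocentres of unit 3, which differentiate the two faces of 24 through the hindered C4(unit 3)–C6(unit 4) bond and the flanking C5 benzyloxy group; this induction is expected to be modest and is the weak point of the step. The other 2,3-cis adduct is a diastereomer of 25 and can be separated here or after step 16, so the stereochemical purity of the final product does not depend on this selectivity, only the throughput does. Capture of 24 by 22 ahead of self-condensation or tert-butoxide addition is secured by the excess of 22 and the slow release of 24.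

**Step 16**
Reactants: 25 C3-silylated tetramer
Product: 27 BrBn5-EC-(4β→6)-BrBn5-EC-(4β→8)-Bn5-EC-(4β→6)-[5,7,3',4'-tetra-O-benzylepicatechin] (free 3-hydroxyl on unit 4), via fluorosilane 26 (not isolated)
Conditions: TBAF, THF, 0 °C; then KHCO3, 30% H2O2, MeOH/THF, rt
Reagents that add atoms: hydrogen peroxide, OO
Why: Tamao–Fleming oxidation: fluoride cleaves the benzyl–silicon bond, hydroperoxide adds to the fluorosilane, and C3 migrates from silicon to oxygen with retention, so the hydroxyl should take the 3α position of epicatechin.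

**Step 17**
Reactants: 27 dibromo nonadeca-O-benzyl tetramer
Product: 28 epicatechin-(4β→6)-epicatechin-(4β→8)-epicatechin-(4β→6)-epicatechin (target)
Conditions: H2 (1 atm), Pd(OH)2/C, Et3N (2.2 equiv), THF/MeOH/H2O, rt; filtration under argon, lyophilisation
Reagents that add atoms: none
Why: Hydrogenolysis cleaves the nineteen benzyl ethers and both aryl C–Br bonds; the amine takes up the hydrogen bromide so that the acid-labile interflavan bonds are not exposed, and no stereocentre is touched.

## Compound list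

1 | (−)-epicatechin | Oc1cc(O)c2c(c1)O[C@H](c1ccc(O)c(O)c1)[C@H](O)C2 | starting material

2 | 5,7,3',4'-tetra-O-benzylepicatechin | c9ccccc9COc1cc(OCc9ccccc9)c2c(c1)O[C@H](c7ccc(OCc9ccccc9)c(OCc9ccccc9)c7)[C@H](O)C2 | intermediate (not isolated)

3 | 3,5,7,3',4'-penta-O-benzylepicatechin (Bn5-EC) | c9ccccc9COc1cc(OCc9ccccc9)c2c(c1)O[C@H](c7ccc(OCc9ccccc9)c(OCc9ccccc9)c7)[C@H](OCc9ccccc9)C2 | intermediate

4 | 4β-(2-ethoxyethoxy)-Bn5-EC | c9ccccc9COc1cc(OCc9ccccc9)c2c(c1)O[C@H](c7ccc(OCc9ccccc9)c(OCc9ccccc9)c7)[C@H](OCc9ccccc9)[C@H]2OCCOCC | intermediate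

5 | 8-bromo-4β-(2-ethoxyethoxy)-Bn5-EC | c9ccccc9COc1cc(OCc9ccccc9)c2c(c1Br)O[C@H](c7ccc(OCc9ccccc9)c(OCc9ccccc9)c7)[C@H](OCc9ccccc9)[C@H]2OCCOCC | intermediate

6 | 8-bromo-4β-[(2,6-dimethylphenyl)sulfanyl]-Bn5-EC | c9ccccc9COc1cc(OCc9ccccc9)c2c(c1Br)O[C@H](c7ccc(OCc9ccccc9)c(OCc9ccccc9)c7)[C@H](OCc9ccccc9)[C@H]2Sc1c(C)cccc1C | intermediate

7 | BrBn5-EC-(4β→6)-[4β-(2,6-dimethylphenylsulfanyl)-BrBn5-EC] | c9ccccc9COc1cc(OCc9ccccc9)c2c(c1Br)O[C@H](c7ccc(OCc9ccccc9)c(OCc9ccccc9)c7)[C@H](OCc9ccccc9)[C@H]2c1c(OCc9ccccc9)c(Br)c2c(c1OCc9ccccc9)[C@H](Sc4c(C)cccc4C)[C@@H](OCc9ccccc9)[C@@H](c7ccc(OCc9ccccc9)c(OCc9ccccc9)c7)O2 | intermediate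

8 | BrBn5-EC-(4β→6)-BrBn5-EC-(4β→8)-[4β-(2-ethoxyethoxy)-Bn5-EC] | c9ccccc9COc1cc(OCc9ccccc9)c2c(c1Br)O[C@H](c7ccc(OCc9ccccc9)c(OCc9ccccc9)c7)[C@H](OCc9ccccc9)[C@H]2c1c(OCc9ccccc9)c(Br)c2c(c1OCc9ccccc9)[C@H](c1c(OCc9ccccc9)cc(OCc9ccccc9)c3c1O[C@H](c7ccc(OCc9ccccc9)c(OCc9ccccc9)c7)[C@H](OCc9ccccc9)[C@H]3OCCOCC)[C@@H](OCc9ccccc9)[C@@H](c7ccc(OCc9ccccc9)c(OCc9ccccc9)c7)O2 | intermediate

9 | 3,5-bis(benzyloxy)phenol | Oc1cc(OCc2ccccc2)cc(OCc2ccccc2)c1 | starting material

10 | [3,5-bis(benzyloxy)phenoxy]triisopropylsilane | CC(C)[Si](C(C)C)(C(C)C)Oc1cc(OCc2ccccc2)cc(OCc2ccccc2)c1 | intermediate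

11 | [2,6-bis(benzyloxy)-4-(triisopropylsilyloxy)phenyl]lithium | [Li]c1c(OCc2ccccc2)cc(O[Si](C(C)C)(C(C)C)C(C)C)cc1OCc2ccccc2 | intermediate (not isolated)

12 | [2,6-bis(benzyloxy)-4-(triisopropylsilyloxy)phenyl]trimethylstannane | C[Sn](C)(C)c1c(OCc2ccccc2)cc(O[Si](C(C)C)(C(C)C)C(C)C)cc1OCc2ccccc2 | intermediate

13 | trimer with 4β-[2,6-bis(benzyloxy)-4-(triisopropylsilyloxy)phenyl] on unit 3 | c9ccccc9COc1cc(OCc9ccccc9)c2c(c1Br)O[C@H](c7ccc(OCc9ccccc9)c(OCc9ccccc9)c7)[C@H](OCc9ccccc9)[C@H]2c1c(OCc9ccccc9)c(Br)c2c(c1OCc9ccccc9)[C@H](c1c(OCc9ccccc9)cc(OCc9ccccc9)c3c1O[C@H](c7ccc(OCc9ccccc9)c(OCc9ccccc9)c7)[C@H](OCc9ccccc9)[C@H]3c1c(OCc9ccccc9)cc(O[Si](C(C)C)(C(C)C)C(C)C)cc1OCc9ccccc9)[C@@H](OCc9ccccc9)[C@@H](c7ccc(OCc9ccccc9)c(OCc9ccccc9)c7)O2 | intermediate (not isolated)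

14 | trimer with 4β-[2,6-bis(benzyloxy)-4-hydroxyphenyl] on unit 3 | c9ccccc9COc1cc(OCc9ccccc9)c2c(c1Br)O[C@H](c7ccc(OCc9ccccc9)c(OCc9ccccc9)c7)[C@H](OCc9ccccc9)[C@H]2c1c(OCc9ccccc9)c(Br)c2c(c1OCc9ccccc9)[C@H](c1c(OCc9ccccc9)cc(OCc9ccccc9)c3c1O[C@H](c7ccc(OCc9ccccc9)c(OCc9ccccc9)c7)[C@H](OCc9ccccc9)[C@H]3c1c(OCc9ccccc9)cc(O)cc1OCc9ccccc9)[C@@H](OCc9ccccc9)[C@@H](c7ccc(OCc9ccccc9)c(OCc9ccccc9)c7)O2 | intermediate

15 | trimer with 4β-[2,6-bis(benzyloxy)-3-formyl-4-hydroxyphenyl] on unit 3 | c9ccccc9COc1cc(OCc9ccccc9)c2c(c1Br)O[C@H](c7ccc(OCc9ccccc9)c(OCc9ccccc9)c7)[C@H](OCc9ccccc9)[C@H]2c1c(OCc9ccccc9)c(Br)c2c(c1OCc9ccccc9)[C@H](c1c(OCc9ccccc9)cc(OCc9ccccc9)c3c1O[C@H](c7ccc(OCc9ccccc9)c(OCc9ccccc9)c7)[C@H](OCc9ccccc9)[C@H]3c1c(OCc9ccccc9)cc(O)c(C=O)c1OCc9ccccc9)[C@@H](OCc9ccccc9)[C@@H](c7ccc(OCc9ccccc9)c(OCc9ccccc9)c7)O2 | intermediate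

16 | trimer with 4β-[2,6-bis(benzyloxy)-4-hydroxy-3-(hydroxymethyl)phenyl] on unit 3 (saligenin, key-step partner) | c9ccccc9COc1cc(OCc9ccccc9)c2c(c1Br)O[C@H](c7ccc(OCc9ccccc9)c(OCc9ccccc9)c7)[C@H](OCc9ccccc9)[C@H]2c1c(OCc9ccccc9)c(Br)c2c(c1OCc9ccccc9)[C@H](c1c(OCc9ccccc9)cc(OCc9ccccc9)c3c1O[C@H](c7ccc(OCc9ccccc9)c(OCc9ccccc9)c7)[C@H](OCc9ccccc9)[C@H]3c1c(OCc9ccccc9)cc(O)c(CO)c1OCc9ccccc9)[C@@H](OCc9ccccc9)[C@@H](c7ccc(OCc9ccccc9)c(OCc9ccccc9)c7)O2 | intermediate

17 | 3,4-bis(benzyloxy)benzaldehyde | O=Cc1ccc(OCc2ccccc2)c(OCc2ccccc2)c1 | starting material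

18 | 1,2-bis(benzyloxy)-4-ethynylbenzene | C#Cc1ccc(OCc2ccccc2)c(OCc2ccccc2)c1 | intermediate

19 | benzylchlorodimethylsilane | C[Si](C)(Cl)Cc1ccccc1 | starting material

20 | lithium [3,4-bis(benzyloxy)phenyl]acetylide | [Li]C#Cc1ccc(OCc2ccccc2)c(OCc2ccccc2)c1 | intermediate (not isolated)

21 | benzyl{[3,4-bis(benzyloxy)phenyl]ethynyl}dimethylsilane | C[Si](C)(Cc1ccccc1)C#Cc1ccc(OCc2ccccc2)c(OCc2ccccc2)c1 | intermediate

22 | (Z)-benzyl{2-[3,4-bis(benzyloxy)phenyl]ethenyl}dimethylsilane (key-step partner) | C[Si](C)(Cc1ccccc1)/C=C\c1ccc(OCc2ccccc2)c(OCc2ccccc2)c1 | intermediate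

23 | chloromagnesium phenoxide of the benzylic tert-butyl carbonate of 16 | c9ccccc9COc1cc(OCc9ccccc9)c2c(c1Br)O[C@H](c7ccc(OCc9ccccc9)c(OCc9ccccc9)c7)[C@H](OCc9ccccc9)[C@H]2c1c(OCc9ccccc9)c(Br)c2c(c1OCc9ccccc9)[C@H](c1c(OCc9ccccc9)cc(OCc9ccccc9)c3c1O[C@H](c7ccc(OCc9ccccc9)c(OCc9ccccc9)c7)[C@H](OCc9ccccc9)[C@H]3c1c(OCc9ccccc9)cc([O-])c(COC(=O)OC(C)(C)C)c1OCc9ccccc9)[C@@H](OCc9ccccc9)[C@@H](c7ccc(OCc9ccccc9)c(OCc9ccccc9)c7)O2.[Mg+2].[Cl-] | intermediate (not isolated)

24 | o-quinone methide of ring A of unit 4 (3,5-bis(benzyloxy)-6-methylidenecyclohexa-2,4-dien-1-one carrying the trimer at C4) | c9ccccc9COc1cc(OCc9ccccc9)c2c(c1Br)O[C@H](c7ccc(OCc9ccccc9)c(OCc9ccccc9)c7)[C@H](OCc9ccccc9)[C@H]2c1c(OCc9ccccc9)c(Br)c2c(c1OCc9ccccc9)[C@H](c1c(OCc9ccccc9)cc(OCc9ccccc9)c3c1O[C@H](c7ccc(OCc9ccccc9)c(OCc9ccccc9)c7)[C@H](OCc9ccccc9)[C@H]3C1=C(OCc9ccccc9)C(=C)C(=O)C=C1OCc9ccccc9)[C@@H](OCc9ccccc9)[C@@H](c7ccc(OCc9ccccc9)c(OCc9ccccc9)c7)O2 | intermediate (not isolated)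

25 | benzylated dibromo tetramer with 3α-benzyldimethylsilyl on unit 4 (key-step product) | c9ccccc9COc1cc(OCc9ccccc9)c2c(c1Br)O[C@H](c7ccc(OCc9ccccc9)c(OCc9ccccc9)c7)[C@H](OCc9ccccc9)[C@H]2c1c(OCc9ccccc9)c(Br)c2c(c1OCc9ccccc9)[C@H](c1c(OCc9ccccc9)cc(OCc9ccccc9)c3c1O[C@H](c7ccc(OCc9ccccc9)c(OCc9ccccc9)c7)[C@H](OCc9ccccc9)[C@H]3c1c(OCc9ccccc9)cc3c(c1OCc9ccccc9)C[C@@H]([Si](C)(C)Cc9ccccc9)[C@@H](c7ccc(OCc9ccccc9)c(OCc9ccccc9)c7)O3)[C@@H](OCc9ccccc9)[C@@H](c7ccc(OCc9ccccc9)c(OCc9ccccc9)c7)O2 | intermediate

26 | benzylated dibromo tetramer with 3α-fluorodimethylsilyl on unit 4 | c9ccccc9COc1cc(OCc9ccccc9)c2c(c1Br)O[C@H](c7ccc(OCc9ccccc9)c(OCc9ccccc9)c7)[C@H](OCc9ccccc9)[C@H]2c1c(OCc9ccccc9)c(Br)c2c(c1OCc9ccccc9)[C@H](c1c(OCc9ccccc9)cc(OCc9ccccc9)c3c1O[C@H](c7ccc(OCc9ccccc9)c(OCc9ccccc9)c7)[C@H](OCc9ccccc9)[C@H]3c1c(OCc9ccccc9)cc3c(c1OCc9ccccc9)C[C@@H]([Si](C)(C)F)[C@@H](c7ccc(OCc9ccccc9)c(OCc9ccccc9)c7)O3)[C@@H](OCc9ccccc9)[C@@H](c7ccc(OCc9ccccc9)c(OCc9ccccc9)c7)O2 | intermediate (not isolated)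

27 | dibromo nonadeca-O-benzyl tetramer with free 3-hydroxyl on unit 4 | c9ccccc9COc1cc(OCc9ccccc9)c2c(c1Br)O[C@H](c7ccc(OCc9ccccc9)c(OCc9ccccc9)c7)[C@H](OCc9ccccc9)[C@H]2c1c(OCc9ccccc9)c(Br)c2c(c1OCc9ccccc9)[C@H](c1c(OCc9ccccc9)cc(OCc9ccccc9)c3c1O[C@H](c7ccc(OCc9ccccc9)c(OCc9ccccc9)c7)[C@H](OCc9ccccc9)[C@H]3c1c(OCc9ccccc9)cc3c(c1OCc9ccccc9)C[C@@H](O)[C@@H](c7ccc(OCc9ccccc9)c(OCc9ccccc9)c7)O3)[C@@H](OCc9ccccc9)[C@@H](c7ccc(OCc9ccccc9)c(OCc9ccccc9)c7)O2 | intermediate

28 | epicatechin-(4β→6)-epicatechin-(4β→8)-epicatechin-(4β→6)-epicatechin | Oc1cc(O)c2c(c1)O[C@H](c1ccc(O)c(O)c1)[C@H](O)[C@H]2c1c(O)cc2c(c1O)[C@H](c1c(O)cc(O)c3c1O[C@H](c1ccc(O)c(O)c1)[C@H](O)[C@H]3c1c(O)cc3c(c1O)C[C@@H](O)[C@@H](c1ccc(O)c(O)c1)O3)[C@@H](O)[C@@H](c1ccc(O)c(O)c1)O2 | target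

## Step count and least certain steps

Total: 17 steps. Longest linear sequence: 12 steps (steps 1, 2, 3, 4, 5, 6, 9, 10, 11, 15, 16, 17). Side branches: steps 7 and 8 (arylstannane), steps 12 to 14 (vinylsilane).

**Step 15 (key step, proposed new method).**
- Most likely failure: poor facial selectivity, because only the remote stereocentres of unit 3 distinguish the two faces of the planar quinone methide, so up to half of the material could go to the wrong 2,3-cis diastereomer.
- Second danger: the addition becomes stepwise. The β-silyl benzylic cation is well stabilised and could lose silicon (formal substitution of the vinylsilane) or rotate before ring closure.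
- Third danger: the quinone methide condenses with itself if the hindered Z-alkene is too slow.
- Fallback with known chemistry, from 8 back to 28: the C4 cation of unit 3 is generated from 8 with TMSOTf at −78 °C and captured at C6 of 8-bromo-3,5,7,3',4'-penta-O-benzylepicatechin F1 (from 3 with NBS), whose C8 is capped. This gives the tribromo eicosa-O-benzyl tetramer F2. Hydrogenolysis of F2 over Pd(OH)2/C with Et3N removes twenty benzyl groups and three bromine atoms and gives 28. Unit 4 then comes from the chiral pool with its configuration in place.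

**Step 5 (first interflavan bond, 4→6).**
- Most likely failure: slow capture at C6 of 6, which is deactivated by bromine, flanked by two benzyloxy groups and close to the 4-arylsulfanyl group. The cation from 5 would then condense with C6 of a second molecule of 5.
- Fallback, from 5 back to 7: the nucleophile is replaced by 8-bromo-3,5,7,3',4'-penta-O-benzylepicatechin F3 (the same compound as F1). It has no C4 substituent, is less hindered, and can be used in large excess and recovered. Coupling gives the dimer BrBn5-EC-(4β→6)-BrBn5-EC F4. DDQ with 2-ethoxyethanol oxidises the only C4 methylene to give the 4β-(2-ethoxyethoxy) dimer F5. Exchange with 2,6-dimethylbenzenethiol and BF3·OEt2 as in step 4 then gives 7.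

**Step 9 (arylation of the trimer).**
- Most likely failure: loss of tin from 12 by adventitious acid before the cation arrives, or slow ipso attack at the doubly flanked carbon, so that the long-lived trimer cation fragments or is captured at a ring position next to the silyloxy group.
- Fallback, from 8 back to 13: the cation from 8 is captured by phloroglucinol (excess, THF/CH2Cl2). Phloroglucinol is small, very nucleophilic and threefold symmetric, so regiochemistry does not arise. This gives the trimer with a 4β-(2,4,6-trihydroxyphenyl) group on unit 3, F6. The unhindered para hydroxyl is silylated with TIPSCl and imidazole to give the 4-O-triisopropylsilyl derivative F7. Benzylation of the two flanking hydroxyls (BnBr, K2CO3) gives 13, which is desilylated to 14 as in step 9.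

**Step 16 (Tamao–Fleming oxidation).**
- Most likely failure: fluoride-induced β-elimination, in which the silicate expels the ring oxygen O1 (an aryloxide two atoms away) and opens the pyran ring instead of losing the benzyl group.
- Fallback, from 18 (with 16) back to 27: the silicon carries an alkoxy group from the start, so that no fluoride-induced C–Si cleavage is needed. The acetylide of 18 is quenched with Me2SiCl2 and then isopropanol and Et3N to give {[3,4-bis(benzyloxy)phenyl]ethynyl}(isopropoxy)dimethylsilane F8. Semi-hydrogenation as in step 14 gives the Z-vinylsilane F9. Cycloaddition with 16 as in step 15 gives the 3α-(isopropoxydimethylsilyl) tetramer F10. Oxidation with H2O2, KHCO3 and KF in MeOH/THF gives 27.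

**Step 17 (global hydrogenolysis).**
- Most likely failure: incomplete cleavage, because two aryl bromides and nineteen ethers must all go, and the bromide released can poison the catalyst. Local acidity could also cleave an interflavan bond.
- Fallback, from 27 back to 28: the bromine atoms are removed first by radical reduction (Bu3SnH, AIBN, toluene, 90 °C) to give the bromine-free nonadeca-O-benzyl tetramer F11 (identical with A3). F11 is then hydrogenolysed over Pd(OH)2/C without amine to give 28.

## Further compounds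

F1 | step 15 | 8-bromo-3,5,7,3',4'-penta-O-benzylepicatechin | c9ccccc9COc1cc(OCc9ccccc9)c2c(c1Br)O[C@H](c7ccc(OCc9ccccc9)c(OCc9ccccc9)c7)[C@H](OCc9ccccc9)C2

F2 | step 15 | tribromo eicosa-O-benzyl tetramer BrBn5-EC-(4β→6)-BrBn5-EC-(4β→8)-Bn5-EC-(4β→6)-BrBn5-EC | c9ccccc9COc1cc(OCc9ccccc9)c2c(c1Br)O[C@H](c7ccc(OCc9ccccc9)c(OCc9ccccc9)c7)[C@H](OCc9ccccc9)[C@H]2c1c(OCc9ccccc9)c(Br)c2c(c1OCc9ccccc9)[C@H](c1c(OCc9ccccc9)cc(OCc9ccccc9)c3c1O[C@H](c7ccc(OCc9ccccc9)c(OCc9ccccc9)c7)[C@H](OCc9ccccc9)[C@H]3c1c(OCc9ccccc9)c(Br)c3c(c1OCc9ccccc9)C[C@@H](OCc9ccccc9)[C@@H](c7ccc(OCc9ccccc9)c(OCc9ccccc9)c7)O3)[C@@H](OCc9ccccc9)[C@@H](c7ccc(OCc9ccccc9)c(OCc9ccccc9)c7)O2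

F3 | step 5 | 8-bromo-3,5,7,3',4'-penta-O-benzylepicatechin (same compound as F1) | c9ccccc9COc1cc(OCc9ccccc9)c2c(c1Br)O[C@H](c7ccc(OCc9ccccc9)c(OCc9ccccc9)c7)[C@H](OCc9ccccc9)C2

F4 | step 5 | BrBn5-EC-(4β→6)-BrBn5-EC (C4 methylene on the lower unit) | c9ccccc9COc1cc(OCc9ccccc9)c2c(c1Br)O[C@H](c7ccc(OCc9ccccc9)c(OCc9ccccc9)c7)[C@H](OCc9ccccc9)[C@H]2c1c(OCc9ccccc9)c(Br)c2c(c1OCc9ccccc9)C[C@@H](OCc9ccccc9)[C@@H](c7ccc(OCc9ccccc9)c(OCc9ccccc9)c7)O2

F5 | step 5 | BrBn5-EC-(4β→6)-[4β-(2-ethoxyethoxy)-BrBn5-EC] | c9ccccc9COc1cc(OCc9ccccc9)c2c(c1Br)O[C@H](c7ccc(OCc9ccccc9)c(OCc9ccccc9)c7)[C@H](OCc9ccccc9)[C@H]2c1c(OCc9ccccc9)c(Br)c2c(c1OCc9ccccc9)[C@H](OCCOCC)[C@@H](OCc9ccccc9)[C@@H](c7ccc(OCc9ccccc9)c(OCc9ccccc9)c7)O2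

F6 | step 9 | trimer with 4β-(2,4,6-trihydroxyphenyl) on unit 3 | c9ccccc9COc1cc(OCc9ccccc9)c2c(c1Br)O[C@H](c7ccc(OCc9ccccc9)c(OCc9ccccc9)c7)[C@H](OCc9ccccc9)[C@H]2c1c(OCc9ccccc9)c(Br)c2c(c1OCc9ccccc9)[C@H](c1c(OCc9ccccc9)cc(OCc9ccccc9)c3c1O[C@H](c7ccc(OCc9ccccc9)c(OCc9ccccc9)c7)[C@H](OCc9ccccc9)[C@H]3c1c(O)cc(O)cc1O)[C@@H](OCc9ccccc9)[C@@H](c7ccc(OCc9ccccc9)c(OCc9ccccc9)c7)O2

F7 | step 9 | trimer with 4β-[2,6-dihydroxy-4-(triisopropylsilyloxy)phenyl] on unit 3 | c9ccccc9COc1cc(OCc9ccccc9)c2c(c1Br)O[C@H](c7ccc(OCc9ccccc9)c(OCc9ccccc9)c7)[C@H](OCc9ccccc9)[C@H]2c1c(OCc9ccccc9)c(Br)c2c(c1OCc9ccccc9)[C@H](c1c(OCc9ccccc9)cc(OCc9ccccc9)c3c1O[C@H](c7ccc(OCc9ccccc9)c(OCc9ccccc9)c7)[C@H](OCc9ccccc9)[C@H]3c1c(O)cc(O[Si](C(C)C)(C(C)C)C(C)C)cc1O)[C@@H](OCc9ccccc9)[C@@H](c7ccc(OCc9ccccc9)c(OCc9ccccc9)c7)O2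

F8 | step 16 | {[3,4-bis(benzyloxy)phenyl]ethynyl}(isopropoxy)dimethylsilane | CC(C)O[Si](C)(C)C#Cc1ccc(OCc2ccccc2)c(OCc2ccccc2)c1

F9 | step 16 | (Z)-{2-[3,4-bis(benzyloxy)phenyl]ethenyl}(isopropoxy)dimethylsilane | CC(C)O[Si](C)(C)/C=C\c1ccc(OCc2ccccc2)c(OCc2ccccc2)c1

F10 | step 16 | benzylated dibromo tetramer with 3α-(isopropoxydimethylsilyl) on unit 4 | c9ccccc9COc1cc(OCc9ccccc9)c2c(c1Br)O[C@H](c7ccc(OCc9ccccc9)c(OCc9ccccc9)c7)[C@H](OCc9ccccc9)[C@H]2c1c(OCc9ccccc9)c(Br)c2c(c1OCc9ccccc9)[C@H](c1c(OCc9ccccc9)cc(OCc9ccccc9)c3c1O[C@H](c7ccc(OCc9ccccc9)c(OCc9ccccc9)c7)[C@H](OCc9ccccc9)[C@H]3c1c(OCc9ccccc9)cc3c(c1OCc9ccccc9)C[C@@H]([Si](C)(C)OC(C)C)[C@@H](c7ccc(OCc9ccccc9)c(OCc9ccccc9)c7)O3)[C@@H](OCc9ccccc9)[C@@H](c7ccc(OCc9ccccc9)c(OCc9ccccc9)c7)O2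

F11 | step 17 | bromine-free nonadeca-O-benzyl tetramer with free 3-hydroxyl on unit 4 (identical with A3) | c9ccccc9COc1cc(OCc9ccccc9)c2c(c1)O[C@H](c7ccc(OCc9ccccc9)c(OCc9ccccc9)c7)[C@H](OCc9ccccc9)[C@H]2c1c(OCc9ccccc9)cc2c(c1OCc9ccccc9)[C@H](c1c(OCc9ccccc9)cc(OCc9ccccc9)c3c1O[C@H](c7ccc(OCc9ccccc9)c(OCc9ccccc9)c7)[C@H](OCc9ccccc9)[C@H]3c1c(OCc9ccccc9)cc3c(c1OCc9ccccc9)C[C@@H](O)[C@@H](c7ccc(OCc9ccccc9)c(OCc9ccccc9)c7)O3)[C@@H](OCc9ccccc9)[C@@H](c7ccc(OCc9ccccc9)c(OCc9ccccc9)c7)O2

A1 | alternative 1 | eicosa-O-benzyl tetramer with bromine at C8 of unit 4 | c9ccccc9COc1cc(OCc9ccccc9)c2c(c1)O[C@H](c7ccc(OCc9ccccc9)c(OCc9ccccc9)c7)[C@H](OCc9ccccc9)[C@H]2c1c(OCc9ccccc9)cc2c(c1OCc9ccccc9)[C@H](c1c(OCc9ccccc9)cc(OCc9ccccc9)c3c1O[C@H](c7ccc(OCc9ccccc9)c(OCc9ccccc9)c7)[C@H](OCc9ccccc9)[C@H]3c1c(OCc9ccccc9)c(Br)c3c(c1OCc9ccccc9)C[C@@H](OCc9ccccc9)[C@@H](c7ccc(OCc9ccccc9)c(OCc9ccccc9)c7)O3)[C@@H](OCc9ccccc9)[C@@H](c7ccc(OCc9ccccc9)c(OCc9ccccc9)c7)O2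

A2 | alternative 2 | 3,5,7-tris(benzyloxy)-4β-(8-bromo-penta-O-benzylepicatechin-6-yl)chroman-2-ol (lactol anomers) | c9ccccc9COc1cc(OCc9ccccc9)c2c(c1)OC(O)[C@H](OCc9ccccc9)[C@H]2c1c(OCc9ccccc9)c(Br)c3c(c1OCc9ccccc9)C[C@@H](OCc9ccccc9)[C@@H](c7ccc(OCc9ccccc9)c(OCc9ccccc9)c7)O3

A3 | alternative 3 | nonadeca-O-benzyl tetramer with free 3-hydroxyl on unit 4 | c9ccccc9COc1cc(OCc9ccccc9)c2c(c1)O[C@H](c7ccc(OCc9ccccc9)c(OCc9ccccc9)c7)[C@H](OCc9ccccc9)[C@H]2c1c(OCc9ccccc9)cc2c(c1OCc9ccccc9)[C@H](c1c(OCc9ccccc9)cc(OCc9ccccc9)c3c1O[C@H](c7ccc(OCc9ccccc9)c(OCc9ccccc9)c7)[C@H](OCc9ccccc9)[C@H]3c1c(OCc9ccccc9)cc3c(c1OCc9ccccc9)C[C@@H](O)[C@@H](c7ccc(OCc9ccccc9)c(OCc9ccccc9)c7)O3)[C@@H](OCc9ccccc9)[C@@H](c7ccc(OCc9ccccc9)c(OCc9ccccc9)c7)O2
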